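**Plan**
1. Numbering (daucane): C1 is the quaternary ring-fusion carbon (its methyl defines the β face), C2/C3 the cyclopentane CH2 groups, C4 the isopropyl carbinol, C5 the ring-fusion CH, C6 the acyloxy CH, C7=C8(Me) the alkene, C9 the ketone, C10 the CH2 between C9 and C1.
2. Retrosynthesis cuts the C6–O acyl bond and the C4–isopropyl bond, returns H5/O6 to a C5=C6 alkene, then cuts C1–C10 (retro-Claisen, re-forming O–C6), turns C9=C10 back into a lactone carbonyl, removes the C8 methyl, and cuts C5–C6 between a 2-metallated cyclopentenone ketal and a succinyl unit.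
3. Enabling feature: C6 carries oxygen and is allylic to C1 through C5, and C9–C10 is an acetyl-type unit, so the atoms C10=C9–O–C6–C5=C1 form an allyl vinyl ether held in a five-membered ring (O, C6, C7, C8, C9).
4. Forward: the cyclopentane is present from the start, the C6–C9 chain is joined at C5, the oxolane is closed as a lactone, and the seven-membered ring arises by Claisen ring expansion of the derived 2-methylidene oxolane; the coumarate is attached last.
5. Stereochemistry: C6 from a CBS reduction, relayed to C1 in the [3,3] shift; H5 and O6 from syn hydroboration anti to the C1 methyl; C4 from isopropyl addition anti to the same methyl.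

Key step: step 6

Remark: 1, 3 and 25 are taken as commercial. Names from 12 onward use the daucane skeleton (C11–C13 isopropyl on C4, C14 methyl on C8, C15 methyl on C1). The C8 centre (steps 4–13) and the C9 carbinol centre (steps 7–13) are carried as epimer mixtures and drawn without configuration, because both carbons become sp2 in step 14.

Step 1
Reactants: 1 2-bromo-3-methylcyclopent-2-en-1-one
Product: 2 6-bromo-7-methyl-1,4-dioxaspiro[4.4]non-6-ene
Conditions: ethylene glycol, p-TsOH·H2O (cat.), benzene, reflux, Dean–Stark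
Reagents that add atoms: ethylene glycol, OCCO
Why: Acid-catalysed ketalisation with azeotropic removal of water, in which the vinylic bromine should keep the double bond from leaving its position, so the ketal forms as drawn.

Step 2
Reactants: 2 6-bromo-7-methyl-1,4-dioxaspiro[4.4]non-6-ene; 3 methyl 4-chloro-4-oxobutanoate
Product: 6 methyl 4-(7-methyl-1,4-dioxaspiro[4.4]non-6-en-6-yl)-4-oxobutanoate, via vinyllithium 4 (not isolated), via vinylzinc chloride 5 (not isolated)
Conditions: n-BuLi, THF, −78 °C; ZnCl2, −78 → 0 °C; then 3, Pd(PPh3)4 (5 mol %), 0 °C → rt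
Reagents that add atoms: none
Why: Bromine–lithium exchange gives the α-ketovinyl anion equivalent, transmetalation to zinc tames it, and the Negishi acylation with the acid chloride should stop at the ketone because the organozinc does not attack the methyl ester or the product.

Step 3
Reactants: 6 methyl 4-(7-methyl-1,4-dioxaspiro[4.4]non-6-en-6-yl)-4-oxobutanoate
Product: 8 (5S)-5-(7-methyl-1,4-dioxaspiro[4.4]non-6-en-6-yl)oxolan-2-one, via hydroxy ester 7 (not isolated)
Conditions: (R)-2-methyl-CBS-oxazaborolidine (20 mol %), BH3·SMe2, THF, −20 °C; MeOH, aqueous work-up; then PPTS (cat.), toluene, 50 °C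
Reagents that add atoms: none
Why: Corey–Bakshi–Shibata reduction in which the fully substituted cyclopentenyl group is the large and the CH2CH2CO2Me chain the small substituent, so the (R)-catalyst should give the (S)-carbinol at C6, which then closes to the γ-lactone under weak acid with loss of methanol.

Step 4
Reactants: 8 (5S)-5-(7-methyl-1,4-dioxaspiro[4.4]non-6-en-6-yl)oxolan-2-one
Product: 10 (5S)-3-methyl-5-(7-methyl-1,4-dioxaspiro[4.4]non-6-en-6-yl)oxolan-2-one, via lithium enolate 9 (not isolated)
Conditions: LDA, THF, −78 °C; MeI, −78 → −40 °C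
Reagents that add atoms: iodomethane, CI
Why: Lactone enolate alkylation at C8, the only enolisable carbon, which places the C14 methyl before the ring expansion and so avoids a later choice between C8 and C10 of the cycloheptanone; the new centre is of no consequence (trans isomer expected to predominate).

Step 5
Reactants: 10 (5S)-3-methyl-5-(7-methyl-1,4-dioxaspiro[4.4]non-6-en-6-yl)oxolan-2-one
Product: 11 (5S)-3-methyl-2-methylidene-5-(7-methyl-1,4-dioxaspiro[4.4]non-6-en-6-yl)oxolane
Conditions: Cp2TiMe2, toluene/THF, 65 °C, dark; filtration through basic Al2O3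
Reagents that add atoms: dimethyltitanocene Cp2TiMe2, C[Ti+2]C.c1cc[cH-]c1.c1cc[cH-]c1
Why: Petasis methylenation, in which thermally generated Cp2Ti=CH2 converts the lactone carbonyl into the exocyclic enol ether under neutral conditions and below the onset of the Claisen shift, leaving the ketal and the C6 centre untouched.

Step 6
Reactants: 11 (5S)-3-methyl-2-methylidene-5-(7-methyl-1,4-dioxaspiro[4.4]non-6-en-6-yl)oxolane
Product: 12 (1R)-4,4-ethylenedioxy-11,12,13-trinordauc-5-en-9-one
Conditions: o-xylene (degassed, dilute), i-Pr2NEt (cat.), base-washed sealed tube, 180 °C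
Reagents that add atoms: none
Why: Thermal [3,3]-sigmatropic (Claisen) rearrangement of the allyl vinyl ether C10=C9–O–C6–C5=C1: C10 bonds to C1 while the allylic C6–O bond breaks, the enol ether becomes the C9 ketone and the alkene moves to C5=C6. The closest known reaction type is the Claisen ring expansion of 2-methylidene-5-alkenyl oxolanes, made by lactone methylenation, to cyclohept-4-enones. The seven-membered ring is not closed end to end: it arises by expansion of the oxolane, which keeps C9, C8, C7 and C6, takes in C5, C1 and C10 and expels the oxygen, through a six-centre array shaped like an 8-oxabicyclo[3.2.1]octane. The quaternary centre C1 is controlled by the C6 carbinol: only the C5–C6 rotamer with C7 cis to C1 can give a cis alkene inside the new ring, and in it the ring oxygen sits on one face of the cyclopentene, so C10 is delivered suprafacially to that face and (S)-C6 becomes (R)-C1. The step needs the concerted path to outrun acid-triggered migration of the exocyclic enol ether and ionisation of the allylic ether, which the non-polar solvent, the amine buffer and base-washed glass should secure; the C8 methyl is a spectator.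

Step 7
Reactants: 12 (1R)-4,4-ethylenedioxy-11,12,13-trinordauc-5-en-9-one
Product: 13 (1R)-4,4-ethylenedioxy-11,12,13-trinordauc-5-en-9-ol
Conditions: NaBH4, MeOH, 0 °C
Reagents that add atoms: none
Why: Borohydride reduction of the only carbonyl group, which masks C9 against borane and the later organometallic reagent; the carbinol configuration is irrelevant because C9 returns to the ketone in step 14.

Step 8
Reactants: 13 (1R)-4,4-ethylenedioxy-11,12,13-trinordauc-5-en-9-ol
Product: 15 (1R)-4,4-ethylenedioxy-9-(4-methoxybenzyloxy)-11,12,13-trinordauc-5-ene, via sodium alkoxide 14 (not isolated)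
Conditions: NaH, THF/DMF, 0 °C; 4-methoxybenzyl chloride, n-Bu4NI (cat.), 0 °C → rt
Reagents that add atoms: 4-methoxybenzyl chloride, COc1ccc(CCl)cc1
Why: Williamson etherification of the unhindered secondary alkoxide gives a p-methoxybenzyl ether that withstands borane, weak acid and organometallic reagents and can later be removed oxidatively beside a silyl ether.

Step 9
Reactants: 15 (1R)-4,4-ethylenedioxy-9-(4-methoxybenzyloxy)-11,12,13-trinordauc-5-ene
Product: 17 (1R)-4,4-ethylenedioxy-9-(4-methoxybenzyloxy)-11,12,13-trinor-5αH-daucan-6α-ol, via C6 alkylborane 16 (not isolated)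
Conditions: BH3·THF (excess), THF, 0 °C → rt; then 3 M NaOH, 30% H2O2, 0 °C → rt
Reagents that add atoms: hydrogen peroxide, OO
Why: Hydroboration–oxidation, in which borane adds syn with boron at the less substituted C6 and hydrogen at C5 and should approach from the α face opposite the pseudoaxial C1 methyl (the pattern of steroidal 5-enes, which give trans-fused 6α-alcohols), so that oxidation with retention sets H5 α and O6 α together.

Step 10
Reactants: 17 (1R)-4,4-ethylenedioxy-9-(4-methoxybenzyloxy)-11,12,13-trinor-5αH-daucan-6α-ol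
Product: 18 (1R)-6α-(tert-butyldimethylsilyloxy)-4,4-ethylenedioxy-9-(4-methoxybenzyloxy)-11,12,13-trinor-5αH-daucane
Conditions: TBSOTf, 2,6-lutidine, CH2Cl2, −78 → 0 °C
Reagents that add atoms: tert-butyldimethylsilyl triflate, CC(C)(C)[Si](C)(C)OS(=O)(=O)C(F)(F)F
Why: Silylation of the hindered secondary alcohol with a silyl triflate and a hindered base, tolerated by the ketal and the benzyl-type ether at low temperature; the silyl ether guards against β-elimination once C4 is a ketone.

Step 11
Reactants: 18 (1R)-6α-(tert-butyldimethylsilyloxy)-4,4-ethylenedioxy-9-(4-methoxybenzyloxy)-11,12,13-trinor-5αH-daucane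
Product: 19 (1R)-6α-(tert-butyldimethylsilyloxy)-9-(4-methoxybenzyloxy)-11,12,13-trinor-5αH-daucan-4-one
Conditions: PPTS, acetone/H2O (9:1), 55 °C
Reagents that add atoms: water, O
Why: Mild acid-catalysed ketal hydrolysis that leaves the hindered silyl ether and the p-methoxybenzyl ether intact, the acid being too weak for fast enolisation toward C5, so H5 should not epimerise and the β-silyloxy group should not be lost.

Step 12
Reactants: 19 (1R)-6α-(tert-butyldimethylsilyloxy)-9-(4-methoxybenzyloxy)-11,12,13-trinor-5αH-daucan-4-one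
Product: 20 (1R)-6α-(tert-butyldimethylsilyloxy)-9-(4-methoxybenzyloxy)-5αH-daucan-4β-ol
Conditions: i-PrMgCl, anhydrous CeCl3, THF, −78 → −20 °C; aqueous work-up
Reagents that add atoms: isopropylmagnesium chloride, CC(C)[Mg]Cl
Why: Organocerium 1,2-addition, chosen because the weakly basic reagent adds to hindered enolisable ketones without enolisation, β-hydride reduction or β-elimination; it should attack the cyclopentanone from the α face, away from the β C1 methyl that lies 1,3 to C4 over the ring, giving the 4β-hydroxyl and the 4α-isopropyl group.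

Step 13
Reactants: 20 (1R)-6α-(tert-butyldimethylsilyloxy)-9-(4-methoxybenzyloxy)-5αH-daucan-4β-ol
Product: 21 (1R)-6α-(tert-butyldimethylsilyloxy)-5αH-daucane-4β,9-diol
Conditions: DDQ, CH2Cl2/pH 7 buffer, 0 °C → rt
Reagents that add atoms: none
Why: Oxidative cleavage of the p-methoxybenzyl ether by DDQ through the benzylic oxocarbenium ion, which spares the silyl ether and the tertiary alcohol.

Step 14
Reactants: 21 (1R)-6α-(tert-butyldimethylsilyloxy)-5αH-daucane-4β,9-diol
Product: 23 (1R)-4β-hydroxy-6α-(tert-butyldimethylsilyloxy)-5αH-dauc-7-en-9-one, via saturated ketone 22 (not isolated)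
Conditions: IBX (3.5 equiv), DMSO, rt then 70 °C
Reagents that add atoms: none
Why: IBX oxidises the secondary alcohol to the ketone and on warming dehydrogenates it (IBX-mediated ketone desaturation); C10 has no β-hydrogen because C1 is quaternary, so only C7–C8 can be desaturated and the methyl-bearing conjugated enone should result, with the tertiary alcohol and the silyl ether inert.

Step 15
Reactants: 23 (1R)-4β-hydroxy-6α-(tert-butyldimethylsilyloxy)-5αH-dauc-7-en-9-one
Product: 24 (1R)-4β,6α-dihydroxy-5αH-dauc-7-en-9-one
Conditions: HF·pyridine, pyridine/THF, 0 °C → rt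
Reagents that add atoms: none
Why: Fluoride cleavage of the secondary silyl ether under buffered, weakly acidic conditions that neither enolise the γ-oxygenated enone nor dehydrate the tertiary alcohol.

Step 16
Reactants: 25 p-coumaric acid
Product: 27 (E)-3-[4-(tert-butyldimethylsilyloxy)phenyl]prop-2-enoic acid, via silyl ester 26 (not isolated)
Conditions: TBSCl (2.5 equiv), imidazole, DMF, rt; then AcOH/THF/H2O, rt
Reagents that add atoms: tert-butyldimethylsilyl chloride, CC(C)(C)[Si](C)(C)Cl
Why: Exhaustive silylation of phenol and acid followed by selective hydrolysis of the far more labile silyl ester leaves the phenol masked and the E alkene untouched.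

Step 17
Reactants: 24 (1R)-4β,6α-dihydroxy-5αH-dauc-7-en-9-one; 27 (E)-3-[4-(tert-butyldimethylsilyloxy)phenyl]prop-2-enoic acid
Product: 28 (1R)-4β-hydroxy-9-oxo-5αH-dauc-7-en-6α-yl (E)-3-[4-(tert-butyldimethylsilyloxy)phenyl]prop-2-enoate
Conditions: DCC, DMAP, CH2Cl2, 0 °C → rt
Reagents that add atoms: none
Why: Steglich esterification, in which the secondary allylic C6 hydroxyl is acylated through the acylpyridinium ion while the tertiary C4 hydroxyl, crowded by the isopropyl group and the ring fusion, should not react; no stereocentre is touched.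

Step 18
Reactants: 28 (1R)-4β-hydroxy-9-oxo-5αH-dauc-7-en-6α-yl (E)-3-[4-(tert-butyldimethylsilyloxy)phenyl]prop-2-enoate
Product: 29 (1R)-4β-hydroxy-9-oxo-5αH-dauc-7-en-6α-yl (E)-3-(4-hydroxyphenyl)prop-2-enoate
Conditions: KHF2, MeOH, rt
Reagents that add atoms: none
Why: Aryl silyl ethers are cleaved selectively by hydrogen difluoride in methanol because phenoxide leaves silicon readily, and the near-neutral medium should spare the allylic ester, the enone and the tertiary alcohol.

**Compound list**
1 | 2-bromo-3-methylcyclopent-2-en-1-one | CC1=C(Br)C(=O)CC1 | starting material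
2 | 6-bromo-7-methyl-1,4-dioxaspiro[4.4]non-6-ene | CC1=C(Br)C2(CC1)OCCO2 | intermediate
3 | methyl 4-chloro-4-oxobutanoate | COC(=O)CCC(Cl)=O | starting material
4 | (7-methyl-1,4-dioxaspiro[4.4]non-6-en-6-yl)lithium | [Li]C1=C(C)CCC12OCCO2 | intermediate (not isolated)
5 | (7-methyl-1,4-dioxaspiro[4.4]non-6-en-6-yl)zinc chloride | Cl[Zn]C1=C(C)CCC12OCCO2 | intermediate (not isolated)
6 | methyl 4-(7-methyl-1,4-dioxaspiro[4.4]non-6-en-6-yl)-4-oxobutanoate | COC(=O)CCC(=O)C1=C(C)CCC12OCCO2 | intermediate
7 | methyl (4S)-4-hydroxy-4-(7-methyl-1,4-dioxaspiro[4.4]non-6-en-6-yl)butanoate | COC(=O)CC[C@H](O)C1=C(C)CCC12OCCO2 | intermediate (not isolated)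
8 | (5S)-5-(7-methyl-1,4-dioxaspiro[4.4]non-6-en-6-yl)oxolan-2-one | O=C1CC[C@H](O1)C2=C(C)CCC23OCCO3 | intermediate
9 | lithium enolate of 8 | [Li]OC1=CC[C@H](O1)C2=C(C)CCC23OCCO3 | intermediate (not isolated)
10 | (5S)-3-methyl-5-(7-methyl-1,4-dioxaspiro[4.4]non-6-en-6-yl)oxolan-2-one, C3 epimers | O=C1C(C)C[C@H](O1)C2=C(C)CCC23OCCO3 | intermediate
11 | (5S)-3-methyl-2-methylidene-5-(7-methyl-1,4-dioxaspiro[4.4]non-6-en-6-yl)oxolane, C3 epimers (Claisen precursor) | C=C1C(C)C[C@H](O1)C2=C(C)CCC23OCCO3 | intermediate
12 | (1R)-4,4-ethylenedioxy-11,12,13-trinordauc-5-en-9-one: C9 ketone, C8 methyl (epimers), C5=C6 alkene, C4 dioxolane, C1 β-methyl (Claisen product) | O=C1C(C)CC=C2[C@](C)(CCC23OCCO3)C1 | intermediate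
13 | (1R)-4,4-ethylenedioxy-11,12,13-trinordauc-5-en-9-ol, C8/C9 epimers | OC1C(C)CC=C2[C@](C)(CCC23OCCO3)C1 | intermediate
14 | sodium alkoxide of 13 | [Na+].[O-]C1C(C)CC=C2[C@](C)(CCC23OCCO3)C1 | intermediate (not isolated)
15 | (1R)-4,4-ethylenedioxy-9-(4-methoxybenzyloxy)-11,12,13-trinordauc-5-ene | COc1ccc(COC2C(C)CC=C3[C@](C)(CCC34OCCO4)C2)cc1 | intermediate
16 | C6 α-alkylborane (RBH2) with H5 α, from 15 | COc1ccc(COC2C(C)C[C@H](B)[C@@H]3[C@](C)(CCC34OCCO4)C2)cc1 | intermediate (not isolated)
17 | (1R)-4,4-ethylenedioxy-9-(4-methoxybenzyloxy)-11,12,13-trinor-5αH-daucan-6α-ol (trans ring fusion) | COc1ccc(COC2C(C)C[C@H](O)[C@@H]3[C@](C)(CCC34OCCO4)C2)cc1 | intermediate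
18 | 6α-tert-butyldimethylsilyl ether of 17 | COc1ccc(COC2C(C)C[C@H](O[Si](C)(C)C(C)(C)C)[C@@H]3[C@](C)(CCC34OCCO4)C2)cc1 | intermediate
19 | (1R)-6α-(tert-butyldimethylsilyloxy)-9-(4-methoxybenzyloxy)-11,12,13-trinor-5αH-daucan-4-one | COc1ccc(COC2C(C)C[C@H](O[Si](C)(C)C(C)(C)C)[C@@H]3[C@](C)(CCC3=O)C2)cc1 | intermediate
20 | (1R)-6α-(tert-butyldimethylsilyloxy)-9-(4-methoxybenzyloxy)-5αH-daucan-4β-ol (4α-isopropyl) | COc1ccc(COC2C(C)C[C@H](O[Si](C)(C)C(C)(C)C)[C@@H]3[C@](C)(CC[C@@]3(O)C(C)C)C2)cc1 | intermediate
21 | (1R)-6α-(tert-butyldimethylsilyloxy)-5αH-daucane-4β,9-diol | OC1C(C)C[C@H](O[Si](C)(C)C(C)(C)C)[C@@H]2[C@](C)(CC[C@@]2(O)C(C)C)C1 | intermediate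
22 | (1R)-4β-hydroxy-6α-(tert-butyldimethylsilyloxy)-5αH-daucan-9-one, C8 epimers | O=C1C(C)C[C@H](O[Si](C)(C)C(C)(C)C)[C@@H]2[C@](C)(CC[C@@]2(O)C(C)C)C1 | intermediate (not isolated)
23 | (1R)-4β-hydroxy-6α-(tert-butyldimethylsilyloxy)-5αH-dauc-7-en-9-one | CC1=C[C@H](O[Si](C)(C)C(C)(C)C)[C@@H]2[C@](C)(CC[C@@]2(O)C(C)C)CC1=O | intermediate
24 | (1R)-4β,6α-dihydroxy-5αH-dauc-7-en-9-one | CC1=C[C@H](O)[C@@H]2[C@](C)(CC[C@@]2(O)C(C)C)CC1=O | intermediate
25 | p-coumaric acid | OC(=O)/C=C/c1ccc(O)cc1 | starting material
26 | tert-butyldimethylsilyl (E)-3-[4-(tert-butyldimethylsilyloxy)phenyl]prop-2-enoate | CC(C)(C)[Si](C)(C)OC(=O)/C=C/c1ccc(O[Si](C)(C)C(C)(C)C)cc1 | intermediate (not isolated)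
27 | (E)-3-[4-(tert-butyldimethylsilyloxy)phenyl]prop-2-enoic acid | OC(=O)/C=C/c1ccc(O[Si](C)(C)C(C)(C)C)cc1 | intermediate
28 | (1R)-4β-hydroxy-9-oxo-5αH-dauc-7-en-6α-yl (E)-3-[4-(tert-butyldimethylsilyloxy)phenyl]prop-2-enoate | CC1=C[C@H](OC(=O)/C=C/c2ccc(O[Si](C)(C)C(C)(C)C)cc2)[C@@H]2[C@](C)(CC[C@@]2(O)C(C)C)CC1=O | intermediate
29 | (1R)-4β-hydroxy-9-oxo-5αH-dauc-7-en-6α-yl (E)-3-(4-hydroxyphenyl)prop-2-enoate, CNP0310968.1; (3R,3aS,4S,8aR) in azulene numbering | CC1=C[C@H](OC(=O)/C=C/c2ccc(O)cc2)[C@@H]2[C@](C)(CC[C@@]2(O)C(C)C)CC1=O | target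

**Step count**
Total: 18 steps. Longest linear sequence: 17 steps (steps 1–15, 17 and 18); step 16 is a one-step side branch.

**Steps most likely to fail**

Step 9. Facial selectivity of the borane addition may be poor: the β face of the C5=C6 alkene carries the C1 methyl, but the α face carries the C10 methylene of the seven-membered ring, and the C8/C9 epimers of 15 may differ in their preference, so cis-fused material could form. The fallback sets C5 and C6 under reagent control and sets out from 15. Hydrolysis of the ketal (PPTS, wet acetone) would give the C4 enone F1, in which C5=C6 is conjugated. Copper-catalysed conjugate borylation (CuCl, NaOt-Bu, a chiral bisphosphine whose enantiomer is chosen to match, B2pin2, MeOH, THF) should place boron on the α face of C6 by ligand control, and the enolate should be protonated at C5 from the α face, anti to the C1 methyl, to give the C6 pinacol boronate F2. Oxidation with NaBO3·4H2O, with retention, would give the β-hydroxy ketone F3, and silylation (TBSOTf, 2,6-lutidine) returns to the route at 19.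

Step 6. The strained transition state that builds a quaternary carbon may be reached too slowly, so that migration of the exocyclic enol ether into the ring or ionisation of the allylic C6–O bond (with loss of chirality transfer) takes over. The fallback sets out from 11 and uses the Lewis-acid-promoted reductive variant of the ring expansion: i-Bu3Al, CH2Cl2, −78 °C → rt. Aluminium bound to the ring oxygen should drive the same C1–C10 bond formation far below the thermal threshold, and the aluminium-bound ketone is reduced in the flask by β-hydride transfer. The route is rejoined at alcohol 13, and no compound outside the list arises (F0).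

Step 14. The one-flask oxidation and dehydrogenation may stall at the saturated ketone or run on to over-oxidation toward C5–C6. The fallback separates the two events and sets out from 21. Dess–Martin periodinane would give ketone 22, now isolated. TMSCl, NaI and Et3N in MeCN should form the more substituted silyl enol ether and silylate the tertiary alcohol, giving the bis(trimethylsilyl) derivative F4; any enol ether toward C10 cannot dehydrogenate and reverts to 22. Saegusa–Ito oxidation with Pd(OAc)2 in MeCN would give the C4-O-trimethylsilyl enone F5, and the HF·pyridine treatment of step 15 removes both silyl groups, returning to the route at 24.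

**Further compounds**
F0 | step 6 | none | none
F1 | step 9 | (1R)-9-(4-methoxybenzyloxy)-11,12,13-trinordauc-5-en-4-one | COc1ccc(COC2C(C)CC=C3[C@](C)(CCC3=O)C2)cc1
F2 | step 9 | (1R)-9-(4-methoxybenzyloxy)-6α-(4,4,5,5-tetramethyl-1,3,2-dioxaborolan-2-yl)-11,12,13-trinor-5αH-daucan-4-one | COc1ccc(COC2C(C)C[C@H](B4OC(C)(C)C(C)(C)O4)[C@@H]3[C@](C)(CCC3=O)C2)cc1
F3 | step 9 | (1R)-6α-hydroxy-9-(4-methoxybenzyloxy)-11,12,13-trinor-5αH-daucan-4-one | COc1ccc(COC2C(C)C[C@H](O)[C@@H]3[C@](C)(CCC3=O)C2)cc1
F4 | step 14 | (1R)-6α-(tert-butyldimethylsilyloxy)-4β,9-bis(trimethylsilyloxy)-5αH-dauc-8-ene | C[Si](C)(C)OC1=C(C)C[C@H](O[Si](C)(C)C(C)(C)C)[C@@H]2[C@](C)(CC[C@@]2(O[Si](C)(C)C)C(C)C)C1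
F5 | step 14 | (1R)-6α-(tert-butyldimethylsilyloxy)-4β-(trimethylsilyloxy)-5αH-dauc-7-en-9-one | CC1=C[C@H](O[Si](C)(C)C(C)(C)C)[C@@H]2[C@](C)(CC[C@@]2(O[Si](C)(C)C)C(C)C)CC1=O
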